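**Assumption:** germacrane-type numbering is used: C1 ring ketone, C2/C3 epoxide carbons (C2 next to C1), C4 CH(CH3), C5 CH2, C6 lactone O–CH, C7 ring CH bearing C11, C8/C9 crotonate carbons (C8 next to C7), C10 C(OH)CH3, C11/C12/C13 lactone α-carbon, carbonyl and exocyclic CH2. The target is then 2S,3S,4R,6R,7S,8S,9R,10S.

## Retrosynthetic overview

1. Target ⇒ ring Z-enone 22 (late nucleophilic epoxidation) ⇒ triol 21 ⇒ acetonide 20.
2. Ten-membered carbocycle: C2=C3 by ring-closing metathesis of the vinyl ketone / terminal alkene 19.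
3. γ-Lactone: C6–C7 by Barbier allylation of (R)-3-methylpent-4-enal 14 with allyl bromide 10, then lactonisation with inversion at C6.
4. Key disconnection C1–C10: an acryloyl anion equivalent (1-lithio-1-methoxyallene) adds to the tartrate-derived methyl ketone 3 under chelation control (sets C10); C8/C9 come from L-tartrate, C4 from an asymmetric allylic alkylation.
5. Ring order: dioxolane (from tartrate, temporary) → lactone → ten-membered carbocycle → epoxide.

## Route

Step 1
Reactants: 1 dimethyl (4R,5R)-2,2-dimethyl-1,3-dioxolane-4,5-dicarboxylate (dimethyl 2,3-O-isopropylidene-L-tartrate)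
Product: 2 (4R,5R)-N4,N5-dimethoxy-N4,N5,2,2-tetramethyl-1,3-dioxolane-4,5-dicarboxamide
Conditions: MeNH(OMe)·HCl, i-PrMgCl, THF, −20 °C to 0 °C
Reagents that add atoms: N,O-dimethylhydroxylamine hydrochloride, CNOC.Cl
Why: Ester aminolysis by the magnesium amide of N,O-dimethylhydroxylamine (Weinreb amide formation) converts both esters, and the two tartrate stereocentres are not touched at low temperature.

Step 2
Reactants: 2 (4R,5R)-N4,N5-dimethoxy-N4,N5,2,2-tetramethyl-1,3-dioxolane-4,5-dicarboxamide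
Product: 3 (4R,5R)-5-acetyl-N-methoxy-N,2,2-trimethyl-1,3-dioxolane-4-carboxamide
Conditions: MeMgBr (1.1 equiv), THF, 0 °C; aq. NH4Cl
Reagents that add atoms: methylmagnesium bromide, C[Mg]Br
Why: Grignard addition to a Weinreb amide stops at the chelated tetrahedral magnesium intermediate, and the first addition deactivates the molecule toward a second, so one amide becomes the methyl ketone (C10, C14) while the other is kept for C7.

Step 3
Reactants: 3 (4R,5R)-5-acetyl-N-methoxy-N,2,2-trimethyl-1,3-dioxolane-4-carboxamide; 4 methoxyallene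
Product: 7 (4R,5R)-5-[(2S)-2-hydroxy-3-methoxypenta-3,4-dien-2-yl]-2,2-dimethyl-1,3-dioxolane-4-carbaldehyde, via 1-lithio-1-methoxyallene 5 (not isolated), via lithium alkoxide adduct 6 (not isolated)
Conditions: 4, n-BuLi, THF, −40 °C; then 3 precomplexed with MgBr2·OEt2 (CH2Cl2), −78 °C; then i-Bu2AlH, −78 °C; aq. potassium sodium tartrate
Reagents that add atoms: none
Why: Acyl anion addition: 1-lithio-1-methoxyallene, an acryloyl anion equivalent, attacks the ketone (more electrophilic than the amide) through a Cram chelate in which magnesium bridges the carbonyl and the adjacent dioxolane oxygen, so C1 enters anti to C8 and sets 10S, and i-Bu2AlH added to the same flask reduces the Weinreb amide to the C7 aldehyde while the former ketone is held as its alkoxide.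

Step 4
Reactants: 7 (4R,5R)-5-[(2S)-2-hydroxy-3-methoxypenta-3,4-dien-2-yl]-2,2-dimethyl-1,3-dioxolane-4-carbaldehyde; 8 tert-butyl acrylate
Product: 9 tert-butyl 2-[hydroxy{(4S,5R)-5-[(2S)-2-hydroxy-3-methoxypenta-3,4-dien-2-yl]-2,2-dimethyl-1,3-dioxolan-4-yl}methyl]prop-2-enoate (both carbinol epimers)
Conditions: DABCO (1 equiv), 1,4-dioxane–H2O (1:1), 23 °C, 3 d
Reagents that add atoms: none
Why: Morita–Baylis–Hillman reaction of an activated α-alkoxy aldehyde installs C11–C13; the new carbinol centre forms as a mixture that is erased in step 5, and the allenyl enol ether is inert to amine base.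

Step 5
Reactants: 9 tert-butyl 2-[hydroxy{(4S,5R)-5-[(2S)-2-hydroxy-3-methoxypenta-3,4-dien-2-yl]-2,2-dimethyl-1,3-dioxolan-4-yl}methyl]prop-2-enoate
Product: 10 tert-butyl (2Z)-2-(bromomethyl)-3-{(4S,5R)-5-[(2S)-2-hydroxy-3-methoxypenta-3,4-dien-2-yl]-2,2-dimethyl-1,3-dioxolan-4-yl}prop-2-enoate
Conditions: CBr4, PPh3, 2,6-lutidine, CH2Cl2, −20 °C to 0 °C
Reagents that add atoms: carbon tetrabromide, BrC(Br)(Br)Br
Why: Appel bromination of a Baylis–Hillman alcohol proceeds with allylic transposition (SN2′) to the conjugated, thermodynamically preferred Z-2-(bromomethyl)enoate under neutral conditions that spare the acid-labile allenyl ether and the hindered tertiary alcohol.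

Step 6
Reactants: 11 (E)-1,4-dibromobut-2-ene
Product: 12 (S)-4-bromo-3-methylbut-1-ene
Conditions: MeMgBr, CuBr·SMe2 (1 mol %), Taniaphos (1.2 mol %, enantiomer giving the S bromide), CH2Cl2, −78 °C
Reagents that add atoms: methylmagnesium bromide, C[Mg]Br
Why: Copper-catalysed asymmetric allylic alkylation (SN2′ delivery of methyl from a chiral diphosphine–copper complex) of the symmetrical dibromide gives the branched bromide and sets the C4 methyl stereocentre by ligand control.

Step 7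
Reactants: 12 (S)-4-bromo-3-methylbut-1-ene
Product: 14 (R)-3-methylpent-4-enal, via (R)-2-methylbut-3-enyllithium 13 (not isolated)
Conditions: t-BuLi (2.1 equiv), Et2O, −78 °C; DMF, −78 °C to 0 °C; aq. NH4Cl
Reagents that add atoms: N,N-dimethylformamide, CN(C)C=O
Why: Lithium–halogen exchange followed by Bouveault formylation with DMF adds the aldehyde carbon C6; the stereocentre is β to the carbanion and not involved, and at −78 °C the homoallyllithium does not rearrange.

Step 8
Reactants: 10 tert-butyl (2Z)-2-(bromomethyl)-3-{(4S,5R)-5-[(2S)-2-hydroxy-3-methoxypenta-3,4-dien-2-yl]-2,2-dimethyl-1,3-dioxolan-4-yl}prop-2-enoate; 14 (R)-3-methylpent-4-enal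
Product: 17 tert-butyl (3S,4S,6R)-4-hydroxy-3-{(4S,5R)-5-[(2S)-2-hydroxy-3-oxopent-4-en-2-yl]-2,2-dimethyl-1,3-dioxolan-4-yl}-6-methyl-2-methylideneoct-7-enoate, via allylindium dibromide 15 (not isolated), via allenyl ether adduct 16 (not isolated)
Conditions: In powder, THF–H2O (1:1), 23 °C; then 0.5 M aq. H2SO4, 0 °C
Reagents that add atoms: water, O
Why: Indium-mediated Barbier allylation: the 2-(alkoxycarbonyl)allylindium reacts at its γ-carbon (C7) through a closed chair with the Z-fixed dioxolanyl group axial, giving the syn adduct, and the aldehyde approaches the C7 face anti to C9 with H8 eclipsing the alkene (A(1,3) strain), which sets 7S and 6S; dilute acid then hydrolyses the methoxyallene to the vinyl ketone while the tert-butyl ester prevents lactonisation with retention.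

Step 9
Reactants: 17 tert-butyl (3S,4S,6R)-4-hydroxy-3-{(4S,5R)-5-[(2S)-2-hydroxy-3-oxopent-4-en-2-yl]-2,2-dimethyl-1,3-dioxolan-4-yl}-6-methyl-2-methylideneoct-7-enoate
Product: 19 (4S,5R)-4-{(4S,5R)-5-[(2S)-2-hydroxy-3-oxopent-4-en-2-yl]-2,2-dimethyl-1,3-dioxolan-4-yl}-3-methylidene-5-[(2R)-2-methylbut-3-en-1-yl]oxolan-2-one, via C6 triflate 18 (not isolated)
Conditions: Tf2O (1.1 equiv), 2,6-lutidine, CH2Cl2, −78 °C to 0 °C
Reagents that add atoms: none
Why: O-Triflation of the secondary C6 alcohol followed by intramolecular SN2 attack of the ester carbonyl oxygen (neighbouring-group participation, loss of isobutene) closes the γ-lactone with inversion, turning 6S into the required 6R and giving the 6,7-trans lactone.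

Step 10
Reactants: 19 (4S,5R)-4-{(4S,5R)-5-[(2S)-2-hydroxy-3-oxopent-4-en-2-yl]-2,2-dimethyl-1,3-dioxolan-4-yl}-3-methylidene-5-[(2R)-2-methylbut-3-en-1-yl]oxolan-2-one
Product: 20 (2Z,4R,6R,7S,8S,9R,10S)-10-hydroxy-8,9-O-isopropylidene-1-oxogermacra-2,11(13)-dien-12,6-olide
Conditions: second-generation Hoveyda–Grubbs catalyst (15 mol %), 1,4-benzoquinone (30 mol %), toluene (1 mM), 80 °C, slow addition
Reagents that add atoms: none
Why: Ring-closing metathesis: ruthenium loads on the monosubstituted C3 alkene and closes onto the vinyl ketone (the α-methylene lactone cannot compete because cyclisation onto C11 would create a bridgehead alkene), and the ten-membered enone is expected as the ring-favoured Z isomer.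

Step 11
Reactants: 20 (2Z,4R,6R,7S,8S,9R,10S)-10-hydroxy-8,9-O-isopropylidene-1-oxogermacra-2,11(13)-dien-12,6-olide
Product: 21 (2Z,4R,6R,7R,8S,9R,10S)-8,9,10-trihydroxy-1-oxogermacra-2,11(13)-dien-12,6-olide (same spatial arrangement; the C7 descriptor changes only because the free 8-OH lowers the priority of C8)
Conditions: TFA–H2O (9:1), CH2Cl2, 0 °C to 23 °C
Reagents that add atoms: none
Why: Acid-catalysed acetonide hydrolysis frees the 8,9-diol; the α′-hydroxy enone and the methylene lactone tolerate aqueous acid.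

Step 12
Reactants: 21 (2Z,4R,6R,7R,8S,9R,10S)-8,9,10-trihydroxy-1-oxogermacra-2,11(13)-dien-12,6-olide
Product: 22 (2Z,4R,6R,7S,8S,9R,10S)-8,9-bis[(E)-but-2-enoyloxy]-10-hydroxy-1-oxogermacra-2,11(13)-dien-12,6-olide
Conditions: (E)-crotonic anhydride (3 equiv), DMAP (cat.), i-Pr2NEt, CH2Cl2, 0 °C to 23 °C
Reagents that add atoms: (E)-crotonic anhydride, C/C=C/C(=O)OC(=O)/C=C/C
Why: DMAP-catalysed acylation esterifies the two secondary hydroxyls, whereas the tertiary α-ketol hydroxyl at C10 is too hindered to react, and the anhydride avoids the deconjugation seen with crotonyl chloride.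

Step 13
Reactants: 22 (2Z,4R,6R,7S,8S,9R,10S)-8,9-bis[(E)-but-2-enoyloxy]-10-hydroxy-1-oxogermacra-2,11(13)-dien-12,6-olide
Product: 23 (2S,3S,4R,6R,7S,8S,9R,10S)-8,9-bis[(E)-but-2-enoyloxy]-2,3-epoxy-10-hydroxy-1-oxogermacr-11(13)-en-12,6-olide (CNP0253228.1)
Conditions: t-BuOOH (decane, 1.5 equiv), DBU (0.5 equiv), CH2Cl2, 0 °C
Reagents that add atoms: tert-butyl hydroperoxide, CC(C)(C)OO
Why: Weitz–Scheffer nucleophilic epoxidation: tert-butylperoxide adds to C3 of the ring enone (the best Michael acceptor present), the ring prevents C2–C3 rotation so the cis geometry is kept, and attack from the outer face anti to ring carbon C5 (H4 eclipsing the alkene) should give the 2S,3S epoxide.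

## Compound list

1 | dimethyl (4R,5R)-2,2-dimethyl-1,3-dioxolane-4,5-dicarboxylate | COC(=O)[C@@H]1OC(C)(C)O[C@H]1C(=O)OC | starting material
2 | (4R,5R)-N4,N5-dimethoxy-N4,N5,2,2-tetramethyl-1,3-dioxolane-4,5-dicarboxamide | CON(C)C(=O)[C@@H]1OC(C)(C)O[C@H]1C(=O)N(C)OC | intermediate
3 | (4R,5R)-5-acetyl-N-methoxy-N,2,2-trimethyl-1,3-dioxolane-4-carboxamide | CC(=O)[C@@H]1OC(C)(C)O[C@H]1C(=O)N(C)OC | intermediate
4 | methoxyallene (1-methoxypropa-1,2-diene) | COC=C=C | starting material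
5 | 1-lithio-1-methoxyallene | [Li]C(OC)=C=C | intermediate
6 | lithium alkoxide of (4R,5R)-5-[(2S)-2-hydroxy-3-methoxypenta-3,4-dien-2-yl]-N-methoxy-N,2,2-trimethyl-1,3-dioxolane-4-carboxamide | C=C=C(OC)[C@@](C)(O[Li])[C@@H]1OC(C)(C)O[C@H]1C(=O)N(C)OC | intermediate
7 | (4R,5R)-5-[(2S)-2-hydroxy-3-methoxypenta-3,4-dien-2-yl]-2,2-dimethyl-1,3-dioxolane-4-carbaldehyde | C=C=C(OC)[C@@](C)(O)[C@@H]1OC(C)(C)O[C@H]1C=O | intermediate
8 | tert-butyl acrylate | C=CC(=O)OC(C)(C)C | starting material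
9 | tert-butyl 2-[hydroxy{(4S,5R)-5-[(2S)-2-hydroxy-3-methoxypenta-3,4-dien-2-yl]-2,2-dimethyl-1,3-dioxolan-4-yl}methyl]prop-2-enoate (both C7 carbinol epimers) | C=C=C(OC)[C@@](C)(O)[C@@H]1OC(C)(C)O[C@H]1C(O)C(=C)C(=O)OC(C)(C)C | intermediate
10 | tert-butyl (2Z)-2-(bromomethyl)-3-{(4S,5R)-5-[(2S)-2-hydroxy-3-methoxypenta-3,4-dien-2-yl]-2,2-dimethyl-1,3-dioxolan-4-yl}prop-2-enoate | C=C=C(OC)[C@@](C)(O)[C@@H]1OC(C)(C)O[C@H]1/C=C(\CBr)C(=O)OC(C)(C)C | intermediate
11 | (E)-1,4-dibromobut-2-ene | BrC/C=C/CBr | starting material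
12 | (S)-4-bromo-3-methylbut-1-ene | C=C[C@H](C)CBr | intermediate
13 | [(2R)-2-methylbut-3-en-1-yl]lithium | C=C[C@H](C)C[Li] | intermediate
14 | (R)-3-methylpent-4-enal | C=C[C@H](C)CC=O | intermediate
15 | allylindium dibromide derived from 10 (trivalent indium on C13, drawn as the monomer) | C=C=C(OC)[C@@](C)(O)[C@@H]1OC(C)(C)O[C@H]1/C=C(\C[In](Br)Br)C(=O)OC(C)(C)C | intermediate
16 | tert-butyl (3S,4S,6R)-4-hydroxy-3-{(4S,5R)-5-[(2S)-2-hydroxy-3-methoxypenta-3,4-dien-2-yl]-2,2-dimethyl-1,3-dioxolan-4-yl}-6-methyl-2-methylideneoct-7-enoate | C=C(C(=O)OC(C)(C)C)[C@@H]([C@@H](O)C[C@@H](C)C=C)[C@@H]1OC(C)(C)O[C@H]1[C@](C)(O)C(OC)=C=C | intermediate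
17 | tert-butyl (3S,4S,6R)-4-hydroxy-3-{(4S,5R)-5-[(2S)-2-hydroxy-3-oxopent-4-en-2-yl]-2,2-dimethyl-1,3-dioxolan-4-yl}-6-methyl-2-methylideneoct-7-enoate | C=C(C(=O)OC(C)(C)C)[C@@H]([C@@H](O)C[C@@H](C)C=C)[C@@H]1OC(C)(C)O[C@H]1[C@](C)(O)C(=O)C=C | intermediate
18 | C6 trifluoromethanesulfonate of 17 | C=C(C(=O)OC(C)(C)C)[C@@H]([C@@H](OS(=O)(=O)C(F)(F)F)C[C@@H](C)C=C)[C@@H]1OC(C)(C)O[C@H]1[C@](C)(O)C(=O)C=C | intermediate
19 | (4S,5R)-4-{(4S,5R)-5-[(2S)-2-hydroxy-3-oxopent-4-en-2-yl]-2,2-dimethyl-1,3-dioxolan-4-yl}-3-methylidene-5-[(2R)-2-methylbut-3-en-1-yl]oxolan-2-one | C=C1C(=O)O[C@H](C[C@@H](C)C=C)[C@H]1[C@@H]2OC(C)(C)O[C@H]2[C@](C)(O)C(=O)C=C | intermediate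
20 | (2Z,4R,6R,7S,8S,9R,10S)-10-hydroxy-8,9-O-isopropylidene-1-oxogermacra-2,11(13)-dien-12,6-olide | C=C1C(=O)O[C@@H]2C[C@@H](C)/C=C\C(=O)[C@@](C)(O)[C@@H]3OC(C)(C)O[C@H]3[C@@H]12 | intermediate
21 | (2Z,4R,6R,7R,8S,9R,10S)-8,9,10-trihydroxy-1-oxogermacra-2,11(13)-dien-12,6-olide | C=C1C(=O)O[C@@H]2C[C@@H](C)/C=C\C(=O)[C@@](C)(O)[C@H](O)[C@@H](O)[C@@H]12 | intermediate
22 | (2Z,4R,6R,7S,8S,9R,10S)-8,9-bis[(E)-but-2-enoyloxy]-10-hydroxy-1-oxogermacra-2,11(13)-dien-12,6-olide | C=C1C(=O)O[C@@H]2C[C@@H](C)/C=C\C(=O)[C@@](C)(O)[C@H](OC(=O)/C=C/C)[C@@H](OC(=O)/C=C/C)[C@@H]12 | intermediate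
23 | (2S,3S,4R,6R,7S,8S,9R,10S)-8,9-bis[(E)-but-2-enoyloxy]-2,3-epoxy-10-hydroxy-1-oxogermacr-11(13)-en-12,6-olide (CNP0253228.1) | C=C1C(=O)O[C@@H]2C[C@@H](C)[C@@H]3O[C@@H]3C(=O)[C@@](C)(O)[C@H](OC(=O)/C=C/C)[C@@H](OC(=O)/C=C/C)[C@@H]12 | target

## Step count and risks

Total steps: 13. Longest linear sequence: 11 (steps 1–5 and 8–13, from tartrate 1); steps 6–7 make the side fragment 14.

The three steps most likely to fail:

**Step 10 (ring-closing metathesis).** A ten-membered ring is being closed onto an electron-poor vinyl ketone, so oligomerisation or an E/Z mixture is possible. The fallback sets out from 19: NaBH4 with CeCl3·7H2O in MeOH at −78 °C reduces the vinyl ketone to the bis-allylic alcohol F2 (both C1 epimers). Ring-closing metathesis of this more reactive, non-conjugated diene with the second-generation Grubbs catalyst gives the ring allylic alcohol F3. Dess–Martin oxidation then returns to the route at 20.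

**Step 8 (Barbier allylation).** The syn preference has precedent for Z-2-(bromomethyl)alk-2-enoates, but the facial sense set by the dioxolane stereocentre rests on a model only. The fallback sets out from 10: borylation with B2pin2, KOAc and catalytic Pd2(dba)3 gives the allyl pinacolboronate F1. Allylboration of 14 under a chiral phosphoric acid catalyst (TRIP, enantiomer chosen for the 6S,7S adduct) keeps the closed chair (syn) but lets the catalyst choose the aldehyde face. Aqueous work-up of the borate returns to the route at 16, which is hydrolysed to 17 as in step 8.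

**Step 13 (epoxidation).** Face selectivity is substrate-controlled and unproven, and the methylene lactone is a competing acceptor. The fallback sets out from 22: NaBH4 with CeCl3·7H2O gives the (1S)-allylic alcohol F4 (the epimer required; its formation is itself not guaranteed). Hydroxyl-directed epoxidation with VO(acac)2 and t-BuOOH, which leaves electron-poor alkenes untouched and delivers oxygen cis to the C1 hydroxyl, gives the cis-epoxy alcohol F5. Dess–Martin oxidation returns to the route at 23.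

## Further compounds

F1 | step 8 | tert-butyl (2E)-3-{(4S,5R)-5-[(2S)-2-hydroxy-3-methoxypenta-3,4-dien-2-yl]-2,2-dimethyl-1,3-dioxolan-4-yl}-2-[(4,4,5,5-tetramethyl-1,3,2-dioxaborolan-2-yl)methyl]prop-2-enoate (dioxolanyl group cis to CH2B) | C=C=C(OC)[C@@](C)(O)[C@@H]1OC(C)(C)O[C@H]1/C=C(\CB2OC(C)(C)C(C)(C)O2)C(=O)OC(C)(C)C
F2 | step 10 | lactone 19 with the C1 ketone reduced to the secondary alcohol (both C1 epimers) | C=C1C(=O)O[C@H](C[C@@H](C)C=C)[C@H]1[C@@H]2OC(C)(C)O[C@H]2[C@](C)(O)C(O)C=C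
F3 | step 10 | (2Z)-1,10-dihydroxy-8,9-O-isopropylidenegermacra-2,11(13)-dien-12,6-olide, macrocycle 20 with C1 as carbinol (both C1 epimers) | C=C1C(=O)O[C@@H]2C[C@@H](C)/C=C\C(O)[C@@](C)(O)[C@@H]3OC(C)(C)O[C@H]3[C@@H]12
F4 | step 13 | (1S)-allylic alcohol of 22: (2Z)-8,9-bis[(E)-but-2-enoyloxy]-1,10-dihydroxygermacra-2,11(13)-dien-12,6-olide | C=C1C(=O)O[C@@H]2C[C@@H](C)/C=C\[C@H](O)[C@@](C)(O)[C@H](OC(=O)/C=C/C)[C@@H](OC(=O)/C=C/C)[C@@H]12
F5 | step 13 | (1S)-carbinol of the target: 8,9-bis[(E)-but-2-enoyloxy]-2,3-epoxy-1,10-dihydroxygermacr-11(13)-en-12,6-olide with the epoxide cis to the C1 hydroxyl | C=C1C(=O)O[C@@H]2C[C@@H](C)[C@@H]3O[C@@H]3[C@H](O)[C@@](C)(O)[C@H](OC(=O)/C=C/C)[C@@H](OC(=O)/C=C/C)[C@@H]12
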